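The route opens the terminal oxirane (ring atoms C2, C3 and O) at C2–C3 and C2–O. That ring is a glycidic ester in reduced form. C3 bears a methyl group and the C4 chain, as a methyl ketone carbon does. C2 bears C1, whose oxidation level a hydride can adjust. A Darzens condensation between the C3 ketone and a chiral chloroacetate enolate therefore forms C2–C3, closes the oxirane and sets C2 and C3 in one operation. The precursor is the C3–C15 methyl ketone that already contains the cis C6–C7 oxirane, the E-C10=C11 alkene, the silylated 12R carbinol and the C14 methylidene group.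

Key step: step 6

Numbering: target numbering is used throughout: C1 = CH2OH, C2–C3 and C6–C7 = oxiranes, C10=C11 = E alkene, C12 = carbinol, C13 = CH2, C14 = C(=CH2), C15 = CHMe2.

Assumption (sense of induction in step 6): the chloroenolate is taken to react as the Z(O) potassium enolate (Cl cis to OK) in the ester-like conformation, with the carbinol C–H syn-coplanar to C–OK and the phenyl ring stacked over one face; this model assigns the 2R glycidate to the (1R,2S,5R)-auxiliary, whereas the target needs the 2S glycidate (the C2 descriptor becomes R on reduction only because C1 then ranks below C3), so the (1S,2R,5S)-auxiliary is used, and if a trial run shows the opposite sense the antipodal alcohol is taken with no other change.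

Step 1
Reactants: 1 nerylacetone
Product: 3 (2E,6Z)-2,6-dimethyl-10-oxoundeca-2,6-dienal (C12 keto enal), via C12 allylic alcohol 2 (not isolated)
Conditions: SeO2 (cat.), t-BuOOH, salicylic acid (cat.), CH2Cl2, 0 °C → rt, partial conversion with recovery of 1; crude product then MnO2, CH2Cl2, rt
Reagents that add atoms: tert-butyl hydroperoxide CC(C)(C)OO (oxygen relayed by selenium dioxide O=[Se]=O)
Why: Catalytic SeO2 allylic oxidation (ene reaction followed by [2,3]-sigmatropic shift) attacks the most accessible, terminal trisubstituted alkene at its E-methyl group and so fixes the E-C10=C11 geometry, MnO2 then converges the alcohol/aldehyde mixture on the enal by selective allylic alcohol oxidation, and the free methyl ketone is left alone under these cold catalytic conditions, which spares a ketal that would later need acid for its removal next to an oxirane.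

Step 2
Reactants: 3 C12 keto enal
Product: 4 (2E)-2-methyl-5-[(2S,3R)-2-methyl-3-(3-oxobutyl)oxiran-2-yl]pent-2-enal (6R,7S-epoxy keto enal)
Conditions: 1,2:4,5-di-O-isopropylidene-β-D-erythro-2,3-hexodiulo-2,6-pyranose (0.3 equiv), KHSO5 (as 2KHSO5·KHSO4·K2SO4), K2CO3, Bu4NHSO4, Na2B4O7/Na2H2EDTA buffer, MeCN–CH2(OMe)2–H2O, −5 → 0 °C
Reagents that add atoms: potassium peroxymonosulfate KHSO5 [K+].[O-]S(=O)(=O)OO
Why: In this Shi epoxidation the electrophilic chiral dioxirane formed catalytically from the D-fructose-derived ketone can only attack the electron-rich C6=C7 bond, because C10=C11 is deactivated by conjugation with the formyl group and the C14 methylidene is not yet present, and the spiro transition state that places the single vinylic hydrogen (on C6) next to the catalyst's dioxolane delivers oxygen to the face giving 6R,7S, the Z geometry being carried into the cis oxirane.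

Step 3
Reactants: 4 6R,7S-epoxy keto enal; 5 2,3-dimethylbut-1-ene; 6 (+)-B-methoxydiisopinocampheylborane (from (−)-α-pinene)
Product: 11 (5R,6S,9E,11R)-5,6-epoxy-11-hydroxy-6,10,14-trimethyl-13-methylidenepentadec-9-en-2-one (6R,7S,12R in target numbering), via 2-isopropylallylpotassium 7 (not isolated), via potassium methoxyborate 8 (not isolated), via allylborane 9 (not isolated), via C12 borinate 10 (not isolated)
Conditions: 5 (1.3 equiv), KOt-Bu, n-BuLi (1.1 equiv each), THF, −78 → −50 °C; 6 (1.1 equiv), −78 °C; BF3·OEt2 (1.1 equiv), −78 °C; 4 (1.0 equiv), −78 °C; then NaOH, H2O2, 0 °C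
Reagents that add atoms: 2,3-dimethylbut-1-ene 5 C=C(C)C(C)C (its C6H11 allyl unit, passed on through 7, 8 and 9)
Why: In this Brown-type asymmetric allylboration, metalation of 5 at its methyl group gives a symmetrical allyl anion that is handed to boron, and 9 transfers it through a chair-like six-membered transition state in which the isopinocampheyl groups derived from (−)-α-pinene expose the Re face of the aldehyde and so set 12R, while the aldehyde outruns the methyl ketone at −78 °C with only a slight excess of 9, and BF3·OEt2 is kept below the alkoxide present so that the oxirane meets no free Lewis acid.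

Step 4
Reactants: 11 12R homoallylic alcohol
Product: 12 (5R,6S,9E,11R)-11-(tert-butyldimethylsilyloxy)-5,6-epoxy-6,10,14-trimethyl-13-methylidenepentadec-9-en-2-one (C3–C15 epoxy methyl ketone)
Conditions: TBSCl, imidazole, DMAP (cat.), DMF, rt
Reagents that add atoms: tert-butyldimethylsilyl chloride CC(C)(C)[Si](C)(C)Cl
Why: Imidazole-promoted silylation of a secondary allylic alcohol runs under weakly basic conditions that neither enolise the ketone nor open the acid-sensitive γ,δ-epoxy ketone, creates no stereocentre, and gives an ether that offers KOt-Bu in step 6 no acidic proton, leaving group or carbonyl group.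

Step 5
Reactants: 13 (+)-(1S,2R,5S)-8-phenylmenthol; 14 chloroacetyl chloride
Product: 15 (1S,2R,5S)-8-phenylmenthyl chloroacetate
Conditions: pyridine, DMAP (cat.), CH2Cl2, 0 °C → rt
Reagents that add atoms: chloroacetyl chloride 14 ClCC(Cl)=O
Why: Acylation of the hindered secondary alcohol by an acid chloride under pyridine/DMAP catalysis (nucleophilic acyl substitution) takes place at oxygen and leaves the three ring stereocentres untouched.

Step 6
Reactants: 12 C3–C15 epoxy methyl ketone; 15 (1S,2R,5S)-8-phenylmenthyl chloroacetate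
Product: 18 (1S,2R,5S)-8-phenylmenthyl (2S,3R,6R,7S,10E,12R)-12-(tert-butyldimethylsilyloxy)-2,3:6,7-diepoxy-3,7,11,15-tetramethyl-14-methylidenehexadec-10-enoate, via potassium chloroenolate 16 (not isolated), via chlorohydrin alkoxide 17 (not isolated)
Conditions: 12, 15 (1.5 equiv), CH2Cl2, −78 °C; KOt-Bu (1.5 equiv) added last and slowly; −78 → −20 °C
Reagents that add atoms: (1S,2R,5S)-8-phenylmenthyl chloroacetate 15 ClCC(=O)O[C@H]1C[C@@H](C)CC[C@@H]1C(C)(C)c1ccccc1
Why: KOt-Bu, added last, deprotonates the chlorine-acidified ester 15 rather than ketone 12 to give chloroenolate 16, C2 of which adds to the C3 carbonyl (aldol step, forming C2–C3) to give the tertiary alkoxide 17, whose oxygen then expels chloride from C2 with inversion. This is the Darzens glycidic ester condensation, a reaction type established for ketones with 8-phenylmenthyl chloroacetate and applied here to a more functionalised methyl alkyl ketone. The one ring formed, the C2–C3–O oxirane, closes in the 3-exo-tet mode. C2 is set by the auxiliary, whose phenyl ring covers one face of 16 so that the ketone is met on the open Re face of C2 (2R in 17, 2S in 18 after inversion), and C3 is set by the steric preference for the pathway that places the bulky ester trans to the C4 chain and cis to the smaller methyl group (3R). Three selectivities are needed: enolisation of 15 before 12 (acidity gap and order of addition), chloride displacement by the C3 alkoxide before its 5-exo attack on C6 of the C6–C7 oxirane (activated α-chloro ester against a hindered, unactivated oxirane carbon at low temperature), and methyl-versus-methylene discrimination at C3, which is the weakest of the three, so the C3 epimer is expected as a by-product and should be removable by chromatography because the auxiliary makes all isomers diastereomers. The silyl ether, the two alkenes and the C6–C7 oxirane offer KOt-Bu neither an acidic proton nor a leaving group under these conditions.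

Step 7
Reactants: 18 bis-epoxy glycidic ester
Product: 19 (2R,3R,6R,7S,10E,12R)-12-(tert-butyldimethylsilyloxy)-2,3:6,7-diepoxy-3,7,11,15-tetramethyl-14-methylidenehexadec-10-en-1-ol
Conditions: i-Bu2AlH (3 equiv), CH2Cl2, −78 → −40 °C; aq. KNaC4H4O6
Reagents that add atoms: none
Why: Ester reduction with i-Bu2AlH delivers two hydrides to the α-oxygenated carbonyl group at low temperature faster than either trisubstituted oxirane can be opened, touches no stereocentre (C2 changes its descriptor from S to R only because C1 loses priority to C3) and releases the auxiliary 13 for reuse.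

Step 8
Reactants: 19 C12 silyl ether of the target
Product: 20 (2R,3R,6R,7S,10E,12R)-2,3:6,7-diepoxy-3,7,11,15-tetramethyl-14-methylidenehexadec-10-ene-1,12-diol (target)
Conditions: Bu4NF, AcOH (1:1), THF, 0 °C → rt
Reagents that add atoms: none
Why: Fluoride-induced desilylation is driven by Si–F bond formation, and the acetic acid buffer keeps the medium too weakly basic for a Payne rearrangement of the 2,3-epoxy alcohol or for alkoxide attack on either oxirane.

Compound list
1 | nerylacetone, (5Z)-6,10-dimethylundeca-5,9-dien-2-one | CC(C)=CCC/C(C)=C\CCC(C)=O | starting material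
2 | (5Z,9E)-11-hydroxy-6,10-dimethylundeca-5,9-dien-2-one | OC/C(C)=C/CC/C(C)=C\CCC(C)=O | intermediate
3 | (2E,6Z)-2,6-dimethyl-10-oxoundeca-2,6-dienal | O=C/C(C)=C/CC/C(C)=C\CCC(C)=O | intermediate
4 | (2E)-2-methyl-5-[(2S,3R)-2-methyl-3-(3-oxobutyl)oxiran-2-yl]pent-2-enal | O=C/C(C)=C/CC[C@]1(C)O[C@@H]1CCC(C)=O | intermediate
5 | 2,3-dimethylbut-1-ene | C=C(C)C(C)C | starting material
6 | (+)-B-methoxydiisopinocampheylborane | COB([C@H]1C[C@H]2C[C@@H]([C@@H]1C)C2(C)C)[C@H]1C[C@H]2C[C@@H]([C@@H]1C)C2(C)C | starting material
7 | 2-isopropylallylpotassium | [K+].[CH2-]C(=C)C(C)C | intermediate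
8 | potassium (2-isopropylallyl)(methoxy)diisopinocampheylborate | [K+].C=C(C(C)C)C[B-](OC)([C@H]1C[C@H]2C[C@@H]([C@@H]1C)C2(C)C)[C@H]1C[C@H]2C[C@@H]([C@@H]1C)C2(C)C | intermediate
9 | B-(2-isopropylallyl)diisopinocampheylborane | C=C(C(C)C)CB([C@H]1C[C@H]2C[C@@H]([C@@H]1C)C2(C)C)[C@H]1C[C@H]2C[C@@H]([C@@H]1C)C2(C)C | intermediate
10 | diisopinocampheylborinate of alcohol 11 at O12 | C=C(C[C@@H](OB([C@H]3C[C@H]4C[C@@H]([C@@H]3C)C4(C)C)[C@H]5C[C@H]6C[C@@H]([C@@H]5C)C6(C)C)/C(C)=C/CC[C@]1(C)O[C@@H]1CCC(C)=O)C(C)C | intermediate
11 | (5R,6S,9E,11R)-5,6-epoxy-11-hydroxy-6,10,14-trimethyl-13-methylidenepentadec-9-en-2-one | C=C(C[C@@H](O)/C(C)=C/CC[C@]1(C)O[C@@H]1CCC(C)=O)C(C)C | intermediate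
12 | (5R,6S,9E,11R)-11-(tert-butyldimethylsilyloxy)-5,6-epoxy-6,10,14-trimethyl-13-methylidenepentadec-9-en-2-one | C=C(C[C@@H](O[Si](C)(C)C(C)(C)C)/C(C)=C/CC[C@]1(C)O[C@@H]1CCC(C)=O)C(C)C | intermediate
13 | (+)-(1S,2R,5S)-8-phenylmenthol | O[C@H]1C[C@@H](C)CC[C@@H]1C(C)(C)c1ccccc1 | starting material
14 | chloroacetyl chloride | ClCC(Cl)=O | starting material
15 | (1S,2R,5S)-8-phenylmenthyl chloroacetate | ClCC(=O)O[C@H]1C[C@@H](C)CC[C@@H]1C(C)(C)c1ccccc1 | intermediate
16 | potassium Z(O)-enolate of 15 (Cl cis to OK) | [K+].Cl/C=C(\[O-])O[C@H]1C[C@@H](C)CC[C@@H]1C(C)(C)c1ccccc1 | intermediate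
17 | potassium (2R,3R)-2-chloro-3-oxido ester (aldol adduct of 16 and 12) | [K+].C=C(C[C@@H](O[Si](C)(C)C(C)(C)C)/C(C)=C/CC[C@]1(C)O[C@@H]1CC[C@@](C)([O-])[C@@H](Cl)C(=O)O[C@H]2C[C@@H](C)CC[C@@H]2C(C)(C)c3ccccc3)C(C)C | intermediate
18 | (1S,2R,5S)-8-phenylmenthyl (2S,3R,6R,7S,10E,12R)-12-(tert-butyldimethylsilyloxy)-2,3:6,7-diepoxy-3,7,11,15-tetramethyl-14-methylidenehexadec-10-enoate | C=C(C[C@@H](O[Si](C)(C)C(C)(C)C)/C(C)=C/CC[C@]1(C)O[C@@H]1CC[C@@]1(C)O[C@@H]1C(=O)O[C@H]2C[C@@H](C)CC[C@@H]2C(C)(C)c3ccccc3)C(C)C | intermediate
19 | (2R,3R,6R,7S,10E,12R)-12-(tert-butyldimethylsilyloxy)-2,3:6,7-diepoxy-3,7,11,15-tetramethyl-14-methylidenehexadec-10-en-1-ol | C=C(C[C@@H](O[Si](C)(C)C(C)(C)C)/C(C)=C/CC[C@]1(C)O[C@@H]1CC[C@@]1(C)O[C@@H]1CO)C(C)C | intermediate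
20 | (2R,3R,6R,7S,10E,12R)-2,3:6,7-diepoxy-3,7,11,15-tetramethyl-14-methylidenehexadec-10-ene-1,12-diol | C=C(C[C@@H](O)/C(C)=C/CC[C@]1(C)O[C@@H]1CC[C@@]1(C)O[C@@H]1CO)C(C)C | target

Total step count: 8. Longest linear sequence: 7 (steps 1–4 and 6–8, from 1 to 20).

Steps most likely to fail

Step 6 (Darzens condensation).
- **Risks:** The methyl group and the C4 methylene at C3 may be poorly discriminated, so that much material closes with the ester cis to the chain. The enolate-face bias may be eroded or reversed. The ketone may enolise in competition.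
- **Fallback:** It sets out from 12 and comes back at 19. Horner–Wadsworth–Emmons olefination of 12 with triethyl phosphonoacetate (NaH, THF, 0 °C → rt) should give, after chromatographic removal of the 2Z isomer, the ethyl (2E)-enoate F1. Reduction with i-Bu2AlH (CH2Cl2, −78 °C) leads to the (2E)-allylic alcohol F2. Sharpless asymmetric epoxidation (Ti(Oi-Pr)4, D-(−)-diethyl tartrate, t-BuOOH, 4 Å molecular sieves, CH2Cl2, −20 °C) then acts on C2=C3 alone, the only allylic alcohol in the molecule. It sets 2R,3R through the tartrate and gives 19.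

Step 2 (epoxidation beside a free aldehyde).
- **Risks:** Peroxymonosulfate may attack the formyl group in the basic medium and degrade it oxidatively. Less likely, unselective background epoxidation could lower the enantiomeric purity, which cannot be upgraded at this stage.
- **Fallback:** It sets out from 2, which is then isolated by chromatography after the SeO2 stage of step 1, and comes back at 4. Acetylation (Ac2O, pyridine, DMAP) gives the allylic acetate F3. The same catalytic dioxirane epoxidation now meets no aldehyde, while the acetoxy group deactivates C10=C11 inductively, and should give the 6R,7S-epoxy acetate F4. Methanolysis (K2CO3, MeOH, 0 °C) frees the epoxy allylic alcohol F5. MnO2 in CH2Cl2 oxidises it to 4.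

Step 3 (allylboration beside a free ketone and an oxirane).
- **Risks:** The allyl group may transfer to the C3 ketone in competition with the aldehyde. Boron Lewis acids may open the oxirane.
- **Fallback:** It sets out from 4 and 5 and comes back at 11. 7 is generated from 5 as in step 3 and quenched with Bu3SnCl to give tributyl(2-isopropylallyl)stannane F6. A Keck allylation of 4 with F6 follows (Ti(Oi-Pr)4 and (R)-BINOL, catalytic, 4 Å molecular sieves, CH2Cl2, −20 °C, KF work-up). It uses a mild titanium binaphtholate that activates aldehydes only, leaves ketones and isolated oxiranes alone, needs no BF3 and directs the allyl group to the Re face, giving 11.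

Further compounds
F1 | step 6 | ethyl (2E,6R,7S,10E,12R)-12-(tert-butyldimethylsilyloxy)-6,7-epoxy-3,7,11,15-tetramethyl-14-methylidenehexadeca-2,10-dienoate | C=C(C[C@@H](O[Si](C)(C)C(C)(C)C)/C(C)=C/CC[C@]1(C)O[C@@H]1CC/C(C)=C/C(=O)OCC)C(C)C
F2 | step 6 | (2E,6R,7S,10E,12R)-12-(tert-butyldimethylsilyloxy)-6,7-epoxy-3,7,11,15-tetramethyl-14-methylidenehexadeca-2,10-dien-1-ol | C=C(C[C@@H](O[Si](C)(C)C(C)(C)C)/C(C)=C/CC[C@]1(C)O[C@@H]1CC/C(C)=C/CO)C(C)C
F3 | step 2 | (2E,6Z)-2,6-dimethyl-10-oxoundeca-2,6-dien-1-yl acetate | CC(=O)OC/C(C)=C/CC/C(C)=C\CCC(C)=O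
F4 | step 2 | (2E)-2-methyl-5-[(2S,3R)-2-methyl-3-(3-oxobutyl)oxiran-2-yl]pent-2-en-1-yl acetate | CC(=O)OC/C(C)=C/CC[C@]1(C)O[C@@H]1CCC(C)=O
F5 | step 2 | 4-{(2R,3S)-3-[(3E)-5-hydroxy-4-methylpent-3-en-1-yl]-3-methyloxiran-2-yl}butan-2-one | OC/C(C)=C/CC[C@]1(C)O[C@@H]1CCC(C)=O
F6 | step 3 | tributyl(2-isopropylallyl)stannane | C=C(C(C)C)C[Sn](CCCC)(CCCC)CCCC
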